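# Kazinol K: route proposal through a dearomative oxygenation that closes the chromene

## Analysis of the target

Kazinol K (26) is an achiral 1,3-diarylpropane in which a saturated three-carbon chain joins C1' of a resorcinol (ring A) to C6 of a 2,2-dimethyl-2H-chromen-8-ol (ring B with its fused pyran; chromene numbering O1, C2–C4, C4a, C5–C8, C8a). Ring A carries hydroxyls at C2' and C4' and a 1,1-dimethylallyl group at C5', ortho to the 4'-hydroxyl and para to the 2'-hydroxyl. Ring B is substituted at five of its six carbons: O1 on C8a, a hydroxyl on C8, pyran carbon C4 on C4a, a prenyl group on C5 and the chain on C6; only C7 carries hydrogen. There is no stereocentre, because C2 and the quaternary carbon of the 1,1-dimethylallyl group each bear two methyl groups, so the whole problem is one of regiochemistry. Three different alkenes (terminal vinyl, trisubstituted prenyl, styrenic C3=C4) exclude hydrogenation and hydroboration once they are present. Phenols next to prenyl-type groups cyclise under acid, and the 8-hydroxychromene is a catechol monoether that oxidises easily. The strategy rests on ring B: O1, the 8-hydroxyl and C4–C3–C2 are the tautomer of an ortho-quinone (carbonyls at C8a and C8) with a prenyl group on the neighbouring carbon C4a, and the adjacent carbon substituents at C4a and C5, with oxygen at C8a and a former oxygen at C6, map onto the symmetric 2,3-diprenylhydroquinone 6.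

## Retrosynthetic reasoning

**26 back to 25.** The two ring A hydroxyls are masked as triisopropylsilyl ethers in 25. They are cut last because fluoride removes them without touching the alkenes, and because ring A must carry no free hydroxyl in the oxidation that precedes.

**25 back to 22 (key disconnection).** The O1–C2 bond and the C8–O bond are cut, and C4–C3 returns to the saturated benzylic CH2 of a prenyl group. This gives the seco phenol 22, a 4-alkyl-2,3-diprenylphenol whose only free ortho carbon is the future C8. Forward, a hypervalent iodine oxidant must oxygenate that carbon to the ortho-quinone 23. A tertiary amine must then move one benzylic hydrogen of the prenyl group next to the old phenol carbon onto the new oxygen, giving 24, and the resulting 1-oxatriene must close. The cut is made here because it creates the 8-hydroxyl and the pyran together and lets the precursor be a simple monophenol.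

**22 back to 8 and 19.** After removal of the acetate (22 from 21), the aryl–CH2 bond between ring B and the chain is cut. The ring B carbon involved is the second oxygen-bearing carbon of the symmetric hydroquinone 6, so its C–O bond can become the C–C bond through the triflate 8. The partner is the alkylzinc iodide 20 made from iodide 19. A cut at the ring A end would give up this use of the hydroquinone oxygen and would need a separate source for the chain.

**8 back to 6.** The triflate and the acetate are both placed on the two equivalent hydroxyls of 6. Forward, this is the one desymmetrisation of the route, done on a small and cheap compound.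

**6 back to 4, then to 2 and 3, then to 1.** The hydroquinone is taken back through quinone 5 to its dimethyl ether 4. Each prenyl group is cut between its benzylic CH2 and its vinylic carbon, giving the bis(benzylic bromide) 2 and two equivalents of the alkenyl Grignard reagent 3. Bromide 2 comes from 1, whose two adjacent methyl groups already define the 2,3-pattern. A double aromatic Claisen rearrangement on a hydroquinone diether would be shorter on paper but would have to choose between the 2,3- and the 2,5-pattern. The benzylic route leaves no such choice.

**19 back to 17.** The iodide comes from alcohol 18 and this from methyl ester 17. These are changes of oxidation level only, placed after all thermal chemistry on ring A.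

**17 back to 14.** After removal of the second silyl group (17 from 16), the bond between C5' and the quaternary carbon is cut. This leads through dienone 15 to the O4' prenyl ether 14 (aromatic Claisen rearrangement). Forward, the shift must go to C5' and not to C3'. The silyl ether on O2' is in place before the rearrangement for this reason: it screens C3'.

**14 back to 9.** Silyl ether 14 comes from phenol 13, this from lactone 12 by methanolysis, 12 from 10 and prenyl bromide 11, and 10 from umbelliferone 9 by hydrogenation. The lactone of 10 holds the three-carbon chain and O2' in one ring, so the only free hydroxyl is O4'. The two ring A oxygens are thus differentiated without any selective step.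

## Alternatives that were turned down

**Alternative 1:** Ring A is cut at C1'–C6' and C3'–C4' and is assembled last as a cyclohexane-1,3-dione. Forward, the acetoacetate A3, which already carries the finished chromene on its three-carbon chain, adds as Michael donor to the α-methylene ester A2. The methyl ketone enolate then closes onto the ester of the former acceptor (Claisen condensation) to give the dione ester A1; loss of the ester carbon and dehydrogenation to the resorcinol follow.
- For it: the position of the 1,1-dimethylallyl group is fixed by construction. On this point it is stronger than the chosen route, where that position depends on the direction of a Claisen rearrangement.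
- Against it: the donor carbon of A3 is tertiary and A2 has a tert-alkyl group on its α-carbon. The Michael step therefore makes a quaternary carbon, and the ring closure must attack an ester flanked by a neopentyl-type centre; alkoxide can instead deacetylate A3.
- Against it: A1 must still be dehydrogenated, and the oxidants or the palladium on carbon at high temperature needed for that are unlikely to spare the chromene double bond, the prenyl group and the terminal vinyl group.
- Comparison: A3 presupposes the 5,6,8-substituted chromenol, which is the hard part of the molecule. The chosen strategy puts its key step on that problem and makes ring A by routine steps from 9.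

**Alternative 2:** Ring A is cut at four bonds (C1'–C2', C2'–C3', C4'–C5', C5'–C6'). Forward, irradiation of the unsaturated α-diazo ketone A5 moves the alkenyl group to the diazo carbon (Wolff rearrangement) and gives a vinylketene. This adds the silyloxyalkyne A6 in a [2+2] sense; the cyclobutenone opens (4π) to a dienylketene that closes (6π) and enolises to A4.
- For it: four bonds and one ring in a single operation, a fully defined substitution pattern and two differentiated ring A oxygens. In bonds per step and in convergence it is clearly stronger than the chosen key step.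
- Against it: A5 needs a diazo group on a carbon that also carries the quaternary 1,1-dimethylallyl carbon. Diazo transfer to such a hindered position is doubtful, and so is the [2+2] addition of a ketene with a tert-alkyl group on its α-carbon.
- Against it: the carbene and ketene stage lies next to a vinyl group and allylic C–H bonds, and the light falls on a 2H-chromene, which is itself photoactive (ring opening to an ortho-quinone methide).
- Comparison: ring B must again be complete beforehand. The chosen strategy offers a thermal, non-photochemical key step that makes ring B.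

**Alternative 3:** The C5'–quaternary carbon bond of ring A is taken back to an O4' prenyl ether and the C4a–C4 bond of ring B to a 1,1-dimethylpropargyl ether on the C8a oxygen. Forward, heating A8 triggers the aromatic Claisen rearrangement on ring A. On ring B the propargyl ether rearranges to an ortho-allenyl phenol, a 1,5-hydrogen shift gives an ortho-quinone methide, and oxa-6π closure re-forms O1–C2 to give A7.
- For it: both rearrangements are standard for exactly these substructures, so on precedent it is stronger than the chosen key step. It forms two C–C bonds and a ring in one flask.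
- Against it: A8 is no simpler than the target. Its ring B already needs two adjacent, differentiated oxygens on the same ring as the adjacent prenyl group and chain, with no symmetry to help, and O-alkylation of a phenol flanked by a silyloxy group with a tertiary propargylic electrophile is slow.
- Against it: the two rearrangements have different temperature demands, and the phenol released on ring A stays beside a 1,1-dimethylallyl group for the whole thermolysis (further rearrangement, cyclisation).
- Comparison: the chosen route runs the ring A Claisen rearrangement early on a simple ester. It takes the 8-hydroxyl and the pyran from a symmetric precursor, so the catechol-type pattern never has to be built or differentiated. It pays for this with a key step that has no direct precedent.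

Key step: step 15

Remark: compound 1 is taken to be a catalogue chemical, and the quinone oxygens formed in step 3 are taken to come from water, the methoxy groups leaving as methanol.

## Route

**Step 1**
Reactants: 1 1,4-dimethoxy-2,3-dimethylbenzene
Product: 2 2,3-bis(bromomethyl)-1,4-dimethoxybenzene
Conditions: NBS (2.1 equiv), AIBN (cat.), PhCF3, reflux
Reagents that add atoms: N-bromosuccinimide (first equivalent), O=C1CCC(=O)N1Br; N-bromosuccinimide (second equivalent), O=C1CCC(=O)N1Br
Why: Wohl–Ziegler radical bromination of the two benzylic methyl groups, one equivalent of the bromine source per methyl group; a non-polar solvent and a radical initiator favour the chain process over ionic ring bromination, and this transformation is established for dimethoxy-xylenes of this type.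

**Step 2**
Reactants: 2 2,3-bis(bromomethyl)-1,4-dimethoxybenzene; 3 2-methylprop-1-enylmagnesium bromide
Product: 4 1,4-dimethoxy-2,3-bis(3-methylbut-2-enyl)benzene
Conditions: 3 (2.5 equiv, slow addition), CuI (10 mol %), THF, −30 to 0 °C
Reagents that add atoms: 2-methylprop-1-enylmagnesium bromide (second equivalent of 3), CC(C)=C[Mg]Br
Why: Copper-catalysed coupling of a benzylic bromide with an alkenyl Grignard reagent (Kochi-type sp3–sp2 coupling); each of the two benzylic bromides of 2 takes up one equivalent of 3, so two C4 units are delivered and both benzylic CH2–CH= bonds, and with them both prenyl groups, are formed. Low temperature and slow addition hold back bromine–magnesium exchange.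

**Step 3**
Reactants: 4 1,4-dimethoxy-2,3-bis(3-methylbut-2-enyl)benzene
Product: 6 2,3-bis(3-methylbut-2-enyl)benzene-1,4-diol, via 2,3-diprenyl-1,4-benzoquinone 5 (not isolated)
Conditions: (NH4)2Ce(NO3)6 (2.5 equiv), MeCN/H2O, 0 °C; extract into Et2O; then aq. Na2S2O4, rt, Ar
Reagents that add atoms: water (first equivalent), O; water (second equivalent), O
Why: Oxidative demethylation of a para-dimethoxyarene by tetravalent cerium is fast at 0 °C and is routinely used on prenylated arenes; the quinone is reduced at once by dithionite, so it never meets base, which would isomerise it.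

**Step 4**
Reactants: 6 2,3-bis(3-methylbut-2-enyl)benzene-1,4-diol
Product: 8 4-acetoxy-2,3-bis(3-methylbut-2-enyl)phenyl trifluoromethanesulfonate, via monotriflate 7 (not isolated)
Conditions: Tf2O (1.0 equiv, slow addition), pyridine, CH2Cl2, −78 to 0 °C; then Ac2O, DMAP (cat.), rt
Reagents that add atoms: trifluoromethanesulfonic anhydride, O=S(=O)(OS(=O)(=O)C(F)(F)F)C(F)(F)F; acetic anhydride, CC(=O)OC(C)=O
Why: O-sulfonylation then O-acylation; with a weak base the phenol reacts in neutral form, and the first triflate lowers the nucleophilicity of the remaining hydroxyl, which should favour monotriflation over the statistical outcome. Capping with acetate in the same flask avoids handling the air-sensitive monophenol, and the doubly triflated and doubly acetylated by-products are removed by chromatography.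

**Step 5**
Reactants: 9 umbelliferone (7-hydroxycoumarin)
Product: 10 7-hydroxychroman-2-one
Conditions: H2 (1 atm), Pd on carbon (10 % Pd/C), AcOH, rt
Reagents that add atoms: none
Why: Catalytic hydrogenation of the conjugated C3=C4 bond of a coumarin; it is done before any other alkene is present, and a non-alcoholic solvent keeps the lactone closed.

**Step 6**
Reactants: 10 7-hydroxychroman-2-one; 11 1-bromo-3-methylbut-2-ene (prenyl bromide)
Product: 12 7-(3-methylbut-2-enyloxy)chroman-2-one
Conditions: K2CO3, acetone, rt
Reagents that add atoms: none
Why: Williamson ether synthesis on the only free hydroxyl; the lactone masks the second phenol, so O4' is alkylated without any selectivity problem.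

**Step 7**
Reactants: 12 7-(3-methylbut-2-enyloxy)chroman-2-one
Product: 13 methyl 3-[2-hydroxy-4-(3-methylbut-2-enyloxy)phenyl]propanoate
Conditions: NaOMe (0.1 equiv), MeOH, 0 °C to rt; AcOH quench
Reagents that add atoms: methanol, CO
Why: Methanolysis of an aryl ester (phenoxide is a good leaving group, and methanol as solvent drives the equilibrium to the open hydroxy ester); the product is silylated without delay because it can relactonise on heating.

**Step 8**
Reactants: 13 methyl 3-[2-hydroxy-4-(3-methylbut-2-enyloxy)phenyl]propanoate
Product: 14 methyl 3-[4-(3-methylbut-2-enyloxy)-2-(triisopropylsilyloxy)phenyl]propanoate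
Conditions: TIPSCl, imidazole, DMF, rt
Reagents that add atoms: chlorotriisopropylsilane, CC(C)[Si](Cl)(C(C)C)C(C)C
Why: Standard silylation of a phenol; the bulky silyl ether blocks relactonisation and will screen C3' in the next step.

**Step 9**
Reactants: 14 methyl 3-[4-(3-methylbut-2-enyloxy)-2-(triisopropylsilyloxy)phenyl]propanoate
Product: 16 methyl 3-[4-hydroxy-5-(2-methylbut-3-en-2-yl)-2-(triisopropylsilyloxy)phenyl]propanoate, via cyclohexadienone 15 (not isolated)
Conditions: PhNEt2, 190 °C, Ar (sealed tube)
Reagents that add atoms: none
Why: Aromatic Claisen rearrangement; the [3,3] shift delivers the tertiary terminus of the prenyl group to an ortho carbon, and enolisation of dienone 15 restores the arene (the sp3 centre of 15 is transient, so no stereocentre remains). C5' is expected to win over C3' because C3' lies between two oxygens and is screened by the triisopropylsilyl group, which the C1' chain turns toward C3', and because a donor meta to the ether directs the shift to the position para to itself.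

**Step 10**
Reactants: 16 methyl 3-[4-hydroxy-5-(2-methylbut-3-en-2-yl)-2-(triisopropylsilyloxy)phenyl]propanoate
Product: 17 methyl 3-[5-(2-methylbut-3-en-2-yl)-2,4-bis(triisopropylsilyloxy)phenyl]propanoate
Conditions: TIPSOTf, 2,6-lutidine, CH2Cl2, 0 °C to rt
Reagents that add atoms: triisopropylsilyl trifluoromethanesulfonate, CC(C)[Si](OS(=O)(=O)C(F)(F)F)(C(C)C)C(C)C
Why: Silylation of a hindered phenol with a silyl triflate under buffered conditions; capping the hydroxyl next to the 1,1-dimethylallyl group removes the path to acid-induced cyclisation.

**Step 11**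
Reactants: 17 methyl 3-[5-(2-methylbut-3-en-2-yl)-2,4-bis(triisopropylsilyloxy)phenyl]propanoate
Product: 18 3-[5-(2-methylbut-3-en-2-yl)-2,4-bis(triisopropylsilyloxy)phenyl]propan-1-ol
Conditions: i-Bu2AlH (2.5 equiv), CH2Cl2, −78 to 0 °C
Reagents that add atoms: none
Why: Hydride reduction of the ester to the primary alcohol; aryl silyl ethers and the isolated vinyl group are inert to the aluminium hydride at this temperature.

**Step 12**
Reactants: 18 3-[5-(2-methylbut-3-en-2-yl)-2,4-bis(triisopropylsilyloxy)phenyl]propan-1-ol
Product: 19 1-(3-iodopropyl)-5-(2-methylbut-3-en-2-yl)-2,4-bis(triisopropylsilyloxy)benzene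
Conditions: I2, PPh3, imidazole, CH2Cl2, 0 °C to rt
Reagents that add atoms: iodine (I2), II
Why: Appel-type iodination of a primary alcohol through its alkoxyphosphonium salt; both phenols are silylated, so no chroman can form by intramolecular displacement.

**Step 13**
Reactants: 19 1-(3-iodopropyl)-5-(2-methylbut-3-en-2-yl)-2,4-bis(triisopropylsilyloxy)benzene; 8 4-acetoxy-2,3-bis(3-methylbut-2-enyl)phenyl trifluoromethanesulfonate
Product: 21 4-{3-[5-(2-methylbut-3-en-2-yl)-2,4-bis(triisopropylsilyloxy)phenyl]propyl}-2,3-bis(3-methylbut-2-enyl)phenyl acetate, via alkylzinc iodide 20 (not isolated)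
Conditions: Zn dust (activated with BrCH2CH2Br and Me3SiCl), LiCl, THF, 40 °C; then 8, Pd(OAc)2 (3 mol %), SPhos (6 mol %), THF, rt to 50 °C
Reagents that add atoms: none
Why: LiCl-assisted zinc insertion into a primary alkyl iodide, then Negishi sp3–sp2 coupling with an aryl triflate; a bulky biarylphosphine on zerovalent palladium is suited to ortho-substituted electrophiles and fast reductive elimination of primary alkyl groups. The acetate, silyl ethers and alkenes are inert to the alkylzinc reagent.

**Step 14**
Reactants: 21 4-{3-[5-(2-methylbut-3-en-2-yl)-2,4-bis(triisopropylsilyloxy)phenyl]propyl}-2,3-bis(3-methylbut-2-enyl)phenyl acetate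
Product: 22 4-{3-[5-(2-methylbut-3-en-2-yl)-2,4-bis(triisopropylsilyloxy)phenyl]propyl}-2,3-bis(3-methylbut-2-enyl)phenol (seco phenol)
Conditions: i-Bu2AlH (2.2 equiv), CH2Cl2, −78 °C
Reagents that add atoms: none
Why: Reductive cleavage of the aryl acetate; hydride attacks the only carbonyl group, so the two aryl silyl ethers, which basic methanolysis could endanger, are untouched.

**Step 15**
Reactants: 22 4-{3-[5-(2-methylbut-3-en-2-yl)-2,4-bis(triisopropylsilyloxy)phenyl]propyl}-2,3-bis(3-methylbut-2-enyl)phenol (seco phenol)
Product: 25 Kazinol K ring A bis(triisopropylsilyl) ether, via ortho-quinone 23 (not isolated), via hydroxy ortho-quinone methide 24 (not isolated)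
Conditions: IBX (1.0 equiv), DMF, 0 °C to rt, dark; partition PhMe/aq. NaHCO3, dry (Na2SO4); then Et3N (2 equiv), PhMe, rt to 40 °C, Ar
Reagents that add atoms: 2-iodoxybenzoic acid (IBX), O=C1OI(=O)(O)c2ccccc12
Why: Proposed new method: the free phenol of 22 should bind the pentavalent iodine of IBX and receive oxygen intramolecularly at its single unsubstituted ortho carbon, giving ortho-quinone 23 and 2-iodobenzoic acid; this half is the known IBX ortho-oxygenation of electron-rich phenols. Triethylamine is then expected to carry a proton from the benzylic, allylic CH2 of the prenyl group next to the former phenol carbonyl to the new, distal quinone oxygen, giving the hydroxy ortho-quinone methide 24; the closest known reaction is the amine-induced isomerisation of prenylated para-quinones to chromenols, and what is new is its use on an ortho-quinone generated in the same operation. 24 contains the 1-oxatriene O=C–C=CH–CH=CMe2 and should close the pyran by thermal disrotatory oxa-6π electrocyclisation, forming O1–C2 and restoring the arene, with the new oxygen ending as the 8-hydroxyl. No stereocentre is formed, since C2 carries two methyl groups. The site of oxygenation is fixed by the substitution pattern (one ortho carbon bears a prenyl group, the other is the only free CH), and ring A is spared because its silyl ethers offer the iodine reagent no hydroxyl. The other two benzylic positions of 23 can also tautomerise, to para-quinone methides, but these have no carbonyl placed for ring closure and should revert in a dry medium freed of nucleophiles, so the irreversible electrocyclisation drains the equilibrium. The oxidant is limited to one equivalent and washed out before the base is added, so that none remains to oxidise the product phenol, which again has a free ortho CH.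

**Step 16**
Reactants: 25 Kazinol K ring A bis(triisopropylsilyl) ether
Product: 26 Kazinol K
Conditions: Bu4NF (2.5 equiv), AcOH (2.5 equiv), THF, 0 °C, Ar
Reagents that add atoms: none
Why: Fluoride cleavage of the two aryl silyl ethers; buffering with acetic acid keeps the electron-rich phenoxides protonated and protects the catechol-type chromenol from air oxidation.

## Compound list

1 | 1,4-dimethoxy-2,3-dimethylbenzene | COc1ccc(OC)c(C)c1C | starting material
2 | 2,3-bis(bromomethyl)-1,4-dimethoxybenzene | COc1ccc(OC)c(CBr)c1CBr | intermediate
3 | 2-methylprop-1-enylmagnesium bromide | CC(C)=C[Mg]Br | starting material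
4 | 1,4-dimethoxy-2,3-bis(3-methylbut-2-enyl)benzene | COc1ccc(OC)c(CC=C(C)C)c1CC=C(C)C | intermediate
5 | 2,3-bis(3-methylbut-2-enyl)-1,4-benzoquinone | CC(C)=CCC1=C(CC=C(C)C)C(=O)C=CC1=O | intermediate (not isolated)
6 | 2,3-bis(3-methylbut-2-enyl)benzene-1,4-diol | CC(C)=CCc1c(O)ccc(O)c1CC=C(C)C | intermediate
7 | 4-hydroxy-2,3-bis(3-methylbut-2-enyl)phenyl trifluoromethanesulfonate | CC(C)=CCc1c(O)ccc(OS(=O)(=O)C(F)(F)F)c1CC=C(C)C | intermediate (not isolated)
8 | 4-acetoxy-2,3-bis(3-methylbut-2-enyl)phenyl trifluoromethanesulfonate | CC(=O)Oc1ccc(OS(=O)(=O)C(F)(F)F)c(CC=C(C)C)c1CC=C(C)C | intermediate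
9 | umbelliferone (7-hydroxycoumarin) | O=c1ccc2ccc(O)cc2o1 | starting material
10 | 7-hydroxychroman-2-one | O=C1CCc2ccc(O)cc2O1 | intermediate
11 | 1-bromo-3-methylbut-2-ene (prenyl bromide) | CC(C)=CCBr | starting material
12 | 7-(3-methylbut-2-enyloxy)chroman-2-one | CC(C)=CCOc1ccc2CCC(=O)Oc2c1 | intermediate
13 | methyl 3-[2-hydroxy-4-(3-methylbut-2-enyloxy)phenyl]propanoate | COC(=O)CCc1ccc(OCC=C(C)C)cc1O | intermediate
14 | methyl 3-[4-(3-methylbut-2-enyloxy)-2-(triisopropylsilyloxy)phenyl]propanoate | COC(=O)CCc1ccc(OCC=C(C)C)cc1O[Si](C(C)C)(C(C)C)C(C)C | intermediate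
15 | methyl 3-[3-(2-methylbut-3-en-2-yl)-4-oxo-6-(triisopropylsilyloxy)cyclohexa-1,5-dien-1-yl]propanoate (racemic, transient) | COC(=O)CCC1=CC(C(C)(C)C=C)C(=O)C=C1O[Si](C(C)C)(C(C)C)C(C)C | intermediate (not isolated)
16 | methyl 3-[4-hydroxy-5-(2-methylbut-3-en-2-yl)-2-(triisopropylsilyloxy)phenyl]propanoate | COC(=O)CCc1cc(C(C)(C)C=C)c(O)cc1O[Si](C(C)C)(C(C)C)C(C)C | intermediate
17 | methyl 3-[5-(2-methylbut-3-en-2-yl)-2,4-bis(triisopropylsilyloxy)phenyl]propanoate | COC(=O)CCc1cc(C(C)(C)C=C)c(O[Si](C(C)C)(C(C)C)C(C)C)cc1O[Si](C(C)C)(C(C)C)C(C)C | intermediate
18 | 3-[5-(2-methylbut-3-en-2-yl)-2,4-bis(triisopropylsilyloxy)phenyl]propan-1-ol | OCCCc1cc(C(C)(C)C=C)c(O[Si](C(C)C)(C(C)C)C(C)C)cc1O[Si](C(C)C)(C(C)C)C(C)C | intermediate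
19 | 1-(3-iodopropyl)-5-(2-methylbut-3-en-2-yl)-2,4-bis(triisopropylsilyloxy)benzene | ICCCc1cc(C(C)(C)C=C)c(O[Si](C(C)C)(C(C)C)C(C)C)cc1O[Si](C(C)C)(C(C)C)C(C)C | intermediate
20 | {3-[5-(2-methylbut-3-en-2-yl)-2,4-bis(triisopropylsilyloxy)phenyl]propyl}zinc iodide | I[Zn]CCCc1cc(C(C)(C)C=C)c(O[Si](C(C)C)(C(C)C)C(C)C)cc1O[Si](C(C)C)(C(C)C)C(C)C | intermediate (not isolated)
21 | 4-{3-[5-(2-methylbut-3-en-2-yl)-2,4-bis(triisopropylsilyloxy)phenyl]propyl}-2,3-bis(3-methylbut-2-enyl)phenyl acetate | CC(=O)Oc1ccc(CCCc2cc(C(C)(C)C=C)c(O[Si](C(C)C)(C(C)C)C(C)C)cc2O[Si](C(C)C)(C(C)C)C(C)C)c(CC=C(C)C)c1CC=C(C)C | intermediate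
22 | 4-{3-[5-(2-methylbut-3-en-2-yl)-2,4-bis(triisopropylsilyloxy)phenyl]propyl}-2,3-bis(3-methylbut-2-enyl)phenol (seco phenol) | C=CC(C)(C)c1cc(CCCc2ccc(O)c(CC=C(C)C)c2CC=C(C)C)c(O[Si](C(C)C)(C(C)C)C(C)C)cc1O[Si](C(C)C)(C(C)C)C(C)C | intermediate
23 | 5-{3-[5-(2-methylbut-3-en-2-yl)-2,4-bis(triisopropylsilyloxy)phenyl]propyl}-3,4-bis(3-methylbut-2-enyl)cyclohexa-3,5-diene-1,2-dione (ortho-quinone) | C=CC(C)(C)c1cc(CCCC2=CC(=O)C(=O)C(CC=C(C)C)=C2CC=C(C)C)c(O[Si](C(C)C)(C(C)C)C(C)C)cc1O[Si](C(C)C)(C(C)C)C(C)C | intermediate (not isolated)
24 | 2-hydroxy-6-(3-methylbut-2-enylidene)-5-(3-methylbut-2-enyl)-4-{3-[5-(2-methylbut-3-en-2-yl)-2,4-bis(triisopropylsilyloxy)phenyl]propyl}cyclohexa-2,4-dienone (hydroxy ortho-quinone methide, alkenyl group syn to the carbonyl) | C=CC(C)(C)c1cc(CCCC2=C(CC=C(C)C)/C(=C/C=C(C)C)C(=O)C(O)=C2)c(O[Si](C(C)C)(C(C)C)C(C)C)cc1O[Si](C(C)C)(C(C)C)C(C)C | intermediate (not isolated)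
25 | 2,2-dimethyl-6-{3-[5-(2-methylbut-3-en-2-yl)-2,4-bis(triisopropylsilyloxy)phenyl]propyl}-5-(3-methylbut-2-enyl)-2H-chromen-8-ol (Kazinol K ring A bis(triisopropylsilyl) ether) | C=CC(C)(C)c1cc(CCCc2cc(O)c3c(c2CC=C(C)C)C=CC(C)(C)O3)c(O[Si](C(C)C)(C(C)C)C(C)C)cc1O[Si](C(C)C)(C(C)C)C(C)C | intermediate
26 | Kazinol K, 4-{3-[8-hydroxy-2,2-dimethyl-5-(3-methylbut-2-enyl)-2H-chromen-6-yl]propyl}-6-(2-methylbut-3-en-2-yl)benzene-1,3-diol | C=CC(C)(C)c1cc(CCCc2cc(O)c3c(c2CC=C(C)C)C=CC(C)(C)O3)c(O)cc1O | target

## Step count and least certain steps

Total: 16 steps. Longest linear sequence: 12 steps (steps 5 to 16, from 9 to 26). The ring B branch (steps 1 to 4) joins at step 13.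

**Step 15 (key step, proposed new method).**
- The most likely failure is proton transfer along the wrong side chain of 23. Removing a hydrogen from the CH2 of the second prenyl group or from the first CH2 of the tether is kinetically easier (γ-hydrogens of an enone, against an ε-hydrogen of a dienone for the productive site). The para-quinone methides so formed cannot cyclise, and instead of reverting they may lose a second side-chain proton and aromatise with a new side-chain double bond, or be captured by a nucleophile.
- Self-condensation of the ortho-quinone before base is added, and renewed oxidation of the product phenol by leftover oxidant, are further losses.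
- Fallback by known reactions, from 22, returning at 26. 22 is oxidised with IBX as before, but the quinone is reduced at once with aqueous Na2S2O4 to the catechol, 5-{3-[5-(2-methylbut-3-en-2-yl)-2,4-bis(triisopropylsilyloxy)phenyl]propyl}-3,4-bis(3-methylbut-2-enyl)benzene-1,2-diol F1. One equivalent of TIPSCl with imidazole should silylate the less hindered hydroxyl, the new one beside the ring CH, to give 4-{3-[5-(2-methylbut-3-en-2-yl)-2,4-bis(triisopropylsilyloxy)phenyl]propyl}-2,3-bis(3-methylbut-2-enyl)-6-(triisopropylsilyloxy)phenol F2. DDQ in benzene then removes hydride from the benzylic, allylic CH2 ortho to the free hydroxyl (the standard dehydrogenative cyclisation of ortho-prenylphenols to 2,2-dimethylchromenes) and gives Kazinol K tris(triisopropylsilyl) ether F3. Bu4NF buffered with AcOH removes all three silyl groups and gives 26.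

**Step 9 (Claisen rearrangement).**
- The shift may go in part to C3', which would erode regiochemical purity.
- At 190 °C the ortho-(1,1-dimethylallyl)phenol may react further: hydrogen shift through a spirocyclopropane dienone (abnormal Claisen rearrangement), ring closure of the phenol oxygen onto the side chain, or loss of the five-carbon unit.
- Fallback from 10, returning at 17. 10 is opened with NaOMe in MeOH to methyl 3-(2,4-dihydroxyphenyl)propanoate F4, and both phenols are silylated (TIPSCl, imidazole) to methyl 3-[2,4-bis(triisopropylsilyloxy)phenyl]propanoate F5. NBS in MeCN should brominate only C5', which is para to one silyloxy group and ortho to the other while C3' is buried between both, giving methyl 3-[5-bromo-2,4-bis(triisopropylsilyloxy)phenyl]propanoate F6. A branched-selective Suzuki–Miyaura allyl–aryl coupling of F6 with 3-methylbut-2-enylboronic acid pinacol ester (Pd(OAc)2, a biarylphosphine chosen for attack through the γ-carbon, K3PO4, THF/H2O) places the 1,1-dimethylallyl group on the carbon that carried bromine and gives 17.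

**Step 13 (Negishi coupling).**
- Oxidative addition into an electron-rich triflate flanked by a prenyl group may be slow. The alkylzinc reagent would then be lost by protonation and the alkylpalladium intermediate by β-hydride elimination.
- Fallback from 19, returning at 21. Iodine–lithium exchange on 19 (t-BuLi, 2 equiv, Et2O, −78 °C) and trapping with 9-methoxy-9-borabicyclo[3.3.1]nonane gives the lithium borinate, lithium 9-methoxy-9-{3-[5-(2-methylbut-3-en-2-yl)-2,4-bis(triisopropylsilyloxy)phenyl]propyl}-9-boratabicyclo[3.3.1]nonane F7. F7 is coupled with 8 in a B-alkyl Suzuki–Miyaura reaction (PdCl2(dppf), K3PO4, DMF/THF, rt to 50 °C) to give 21. If the acetate is lost under the basic conditions, 22 is obtained directly.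

**Step 2 (double benzylic coupling).**
- Bromine–magnesium exchange at one benzylic bromide followed by 1,4-elimination would give an ortho-quinodimethane that oligomerises; homocoupling of the Grignard reagent is a second loss.
- Fallback from 2, returning at 4. 2 is coupled twice with 2-methylprop-1-enylboronic acid pinacol ester under Suzuki–Miyaura conditions (Pd(PPh3)4, K3PO4, THF/H2O, 60 °C). A boron nucleophile cannot undergo halogen–metal exchange, so the elimination path is closed; no new intermediate is formed.

## Further compounds

F1 | step 15 | 5-{3-[5-(2-methylbut-3-en-2-yl)-2,4-bis(triisopropylsilyloxy)phenyl]propyl}-3,4-bis(3-methylbut-2-enyl)benzene-1,2-diol | C=CC(C)(C)c1cc(CCCc2cc(O)c(O)c(CC=C(C)C)c2CC=C(C)C)c(O[Si](C(C)C)(C(C)C)C(C)C)cc1O[Si](C(C)C)(C(C)C)C(C)C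
F2 | step 15 | 4-{3-[5-(2-methylbut-3-en-2-yl)-2,4-bis(triisopropylsilyloxy)phenyl]propyl}-2,3-bis(3-methylbut-2-enyl)-6-(triisopropylsilyloxy)phenol | C=CC(C)(C)c1cc(CCCc2cc(O[Si](C(C)C)(C(C)C)C(C)C)c(O)c(CC=C(C)C)c2CC=C(C)C)c(O[Si](C(C)C)(C(C)C)C(C)C)cc1O[Si](C(C)C)(C(C)C)C(C)C
F3 | step 15 | Kazinol K tris(triisopropylsilyl) ether | C=CC(C)(C)c1cc(CCCc2cc(O[Si](C(C)C)(C(C)C)C(C)C)c3c(c2CC=C(C)C)C=CC(C)(C)O3)c(O[Si](C(C)C)(C(C)C)C(C)C)cc1O[Si](C(C)C)(C(C)C)C(C)C
F4 | step 9 | methyl 3-(2,4-dihydroxyphenyl)propanoate | COC(=O)CCc1ccc(O)cc1O
F5 | step 9 | methyl 3-[2,4-bis(triisopropylsilyloxy)phenyl]propanoate | COC(=O)CCc1ccc(O[Si](C(C)C)(C(C)C)C(C)C)cc1O[Si](C(C)C)(C(C)C)C(C)C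
F6 | step 9 | methyl 3-[5-bromo-2,4-bis(triisopropylsilyloxy)phenyl]propanoate | COC(=O)CCc1cc(Br)c(O[Si](C(C)C)(C(C)C)C(C)C)cc1O[Si](C(C)C)(C(C)C)C(C)C
F7 | step 13 | lithium 9-methoxy-9-{3-[5-(2-methylbut-3-en-2-yl)-2,4-bis(triisopropylsilyloxy)phenyl]propyl}-9-boratabicyclo[3.3.1]nonane | [Li+].CO[B-]1(CCCc2cc(C(C)(C)C=C)c(O[Si](C(C)C)(C(C)C)C(C)C)cc2O[Si](C(C)C)(C(C)C)C(C)C)C2CCCC1CCC2
F0 | step 2 | none | none
A1 | alternative 1 | ring A cyclohexane-1,3-dione methyl ester (diastereomer mixture) | COC(=O)C1(CCCc2cc(O[Si](C(C)C)(C(C)C)C(C)C)c3c(c2CC=C(C)C)C=CC(C)(C)O3)CC(C(C)(C)C=C)C(=O)CC1=O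
A2 | alternative 1 | methyl 3,3-dimethyl-2-methylenepent-4-enoate | C=CC(C)(C)C(=C)C(=O)OC
A3 | alternative 1 | methyl 2-acetyl-5-[2,2-dimethyl-5-(3-methylbut-2-enyl)-8-(triisopropylsilyloxy)-2H-chromen-6-yl]pentanoate (racemic) | COC(=O)C(CCCc1cc(O[Si](C(C)C)(C(C)C)C(C)C)c2c(c1CC=C(C)C)C=CC(C)(C)O2)C(C)=O
A4 | alternative 2 | Kazinol K bis-silyl ether (ring A 4'-O-triisopropylsilyl, chromene 8-O-tert-butyldimethylsilyl) | C=CC(C)(C)c1cc(CCCc2cc(O[Si](C)(C)C(C)(C)C)c3c(c2CC=C(C)C)C=CC(C)(C)O3)c(O)cc1O[Si](C(C)C)(C(C)C)C(C)C
A5 | alternative 2 | (E)-10-[8-(tert-butyldimethylsilyloxy)-2,2-dimethyl-5-(3-methylbut-2-enyl)-2H-chromen-6-yl]-4-diazo-3,3-dimethyldeca-1,6-dien-5-one (diazo carbon bearing the 1,1-dimethylallyl group) | C=CC(C)(C)C(=[N+]=[N-])C(=O)/C=C/CCCc1cc(O[Si](C)(C)C(C)(C)C)c2c(c1CC=C(C)C)C=CC(C)(C)O2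
A6 | alternative 2 | triisopropylsilyloxyethyne | C#CO[Si](C(C)C)(C(C)C)C(C)C
A7 | alternative 3 | Kazinol K bis-silyl ether (ring A 2'-O-triisopropylsilyl, chromene 8-O-tert-butyldimethylsilyl) | C=CC(C)(C)c1cc(CCCc2cc(O[Si](C)(C)C(C)(C)C)c3c(c2CC=C(C)C)C=CC(C)(C)O3)c(O[Si](C(C)C)(C(C)C)C(C)C)cc1O
A8 | alternative 3 | ring A prenyl ether, ring B 1,1-dimethylpropargyl ether thermolysis substrate | C#CC(C)(C)Oc1cc(CC=C(C)C)c(CCCc2ccc(OCC=C(C)C)cc2O[Si](C(C)C)(C(C)C)C(C)C)cc1O[Si](C)(C)C(C)(C)C
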